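The route hinges on disconnecting C5–C1', the bond that joins the prenyl group to ring A. The feature used is that C1' on C5 and the hydroxyl on C3a lie on the same face of ring A, flanking the C4 carbonyl, so a two-atom chain tied to O3a meets C5 from that face alone. In a single operation fluoride frees the C4/C6 dione enolate, C5 alkylates with a tethered iodide, the quaternary centre forms and a temporary oxa-bridge (C5, C1', acetal carbon, O, C3a, C4) closes; the acetal carbon becomes C2' by later olefination. The precursor is a (2S,3aR)-para-quinol of a dihydrobenzofuran, O4-silylated, carbinol-silylated, with O–CH(OEt)–CH2I on O3a.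

Key step: step 9

Assumption: the D-fructose-derived Shi ketone is taken to epoxidise the prenyl olefin to the (R)-epoxide, as it does other trisubstituted olefins; if the sense were the reverse, the enantiomeric ketone would be used.

Remark: atom numbers follow the 1-benzofuran skeleton of the target (O1, C2, C3, C3a, C4–C7, C7a; ring A is the carbocycle, ring B the dihydrofuran; C1'–C3' are the prenyl carbons on C5) and are used for the aromatic precursors too. In 15, 17 and the target the descriptors are 2S, 3aR (and 5S): C1' and O3a lie on one face of ring A, the C2 side chain on the other face of ring B.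

Step 1
Reactants: 1 2-methylbenzene-1,3,5-triol; 2 isobutyryl chloride
Product: 3 2-methyl-1-(2,4,6-trihydroxy-3-methylphenyl)propan-1-one
Conditions: AlCl3 (3 equiv), PhNO2, 0 → 60 °C; aq. HCl work-up
Reagents that add atoms: none
Why: Friedel–Crafts C-acylation of the electron-rich triol, in which the two free ring carbons are equivalent so only one ketone can form, and the first acyl group deactivates the ring against a second.

Step 2
Reactants: 3 2-methyl-1-(2,4,6-trihydroxy-3-methylphenyl)propan-1-one; 4 prenyl bromide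
Product: 5 2-methyl-1-[2,4,6-trihydroxy-3-methyl-5-(3-methylbut-2-en-1-yl)phenyl]propan-1-one
Conditions: 4 (1.0 equiv), 10% aq. KOH, 0 °C
Reagents that add atoms: none
Why: C-alkylation of the ambident acylphloroglucinol phenoxide in water (the classical aqueous-alkali C-prenylation) at the one unsubstituted ring carbon, where hydrogen bonding to the phenoxide oxygens favours carbon over oxygen and one equivalent of bromide limits geminal dialkylation.

Step 3
Reactants: 5 2-methyl-1-[2,4,6-trihydroxy-3-methyl-5-(3-methylbut-2-en-1-yl)phenyl]propan-1-one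
Product: 7 4-methyl-6-(3-methylbut-2-en-1-yl)-2-(2-methylpropanoyl)-5-(triisopropylsilyloxy)-1,3-phenylene diacetate, via para-O-triisopropylsilyl ether 6 (not isolated)
Conditions: TIPSCl (1.05 equiv), imidazole, DMF, 0 °C → rt; then Ac2O, Et3N, DMAP (cat.), rt
Reagents that add atoms: triisopropylsilyl chloride CC(C)[Si](Cl)(C(C)C)C(C)C; acetic anhydride CC(=O)OC(C)=O
Why: Silyl ether formation at the most acidic, non-chelated hydroxyl (para to the acyl group, the future O4), followed by DMAP-catalysed acetylation of the two chelated ortho hydroxyls, so that O4 cannot later open the epoxide and no free phenol meets the oxidant of step 4.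

Step 4
Reactants: 7 4-methyl-6-(3-methylbut-2-en-1-yl)-2-(2-methylpropanoyl)-5-(triisopropylsilyloxy)-1,3-phenylene diacetate
Product: 8 4-{[(2R)-3,3-dimethyloxiran-2-yl]methyl}-6-methyl-2-(2-methylpropanoyl)-5-(triisopropylsilyloxy)-1,3-phenylene diacetate
Conditions: D-fructose-derived Shi ketone (0.3 equiv), KHSO5 (as 2KHSO5·KHSO4·K2SO4), K2CO3, Bu4NHSO4, MeCN–CH2(OMe)2–aq. Na2B4O7 buffer, 0 °C
Reagents that add atoms: potassium peroxymonosulfate [K+].[O-]S(=O)(=O)OO
Why: Shi asymmetric epoxidation, in which the chiral dioxirane formed from the ketone and KHSO5 transfers oxygen to one face of the trisubstituted olefin through the spiro transition state and should set the epoxide carbon as R, while the fully masked, acyl-deactivated arene is left alone.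

Step 5
Reactants: 8 4-{[(2R)-3,3-dimethyloxiran-2-yl]methyl}-6-methyl-2-(2-methylpropanoyl)-5-(triisopropylsilyloxy)-1,3-phenylene diacetate
Product: 10 1-[(2S)-6-hydroxy-2-(2-hydroxypropan-2-yl)-5-methyl-4-(triisopropylsilyloxy)-2,3-dihydro-1-benzofuran-7-yl]-2-methylpropan-1-one, via epoxy diphenol 9 (not isolated)
Conditions: K2CO3, MeOH, 0 °C → rt
Reagents that add atoms: none
Why: Base-catalysed methanolysis of the two aryl acetates frees the phenols, and the phenoxide next to the side chain (O1) opens the epoxide at its secondary carbon in a 5-exo-tet SN2 reaction with inversion, which turns the (R)-epoxide into the (2S)-dihydrobenzofuran and leaves the tertiary carbinol.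

Step 6
Reactants: 10 1-[(2S)-6-hydroxy-2-(2-hydroxypropan-2-yl)-5-methyl-4-(triisopropylsilyloxy)-2,3-dihydro-1-benzofuran-7-yl]-2-methylpropan-1-one
Product: 12 1-[(2S)-6-hydroxy-5-methyl-2-[2-(triethylsilyloxy)propan-2-yl]-4-(triisopropylsilyloxy)-2,3-dihydro-1-benzofuran-7-yl]-2-methylpropan-1-one, via bis-triethylsilyl ether 11 (not isolated)
Conditions: TESOTf (2.5 equiv), 2,6-lutidine, CH2Cl2, −78 → 0 °C; then K2CO3, MeOH, 0 °C
Reagents that add atoms: triethylsilyl trifluoromethanesulfonate CC[Si](CC)(CC)OS(=O)(=O)C(F)(F)F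
Why: Silyl triflate silylation of the tertiary carbinol (the chelated phenol is silylated as well), then selective methanolysis of the labile aryl triethylsilyl ether ortho to the acyl group, which the hindered aryl triisopropylsilyl ether and the tertiary alkyl silyl ether should survive.

Step 7
Reactants: 12 1-[(2S)-6-hydroxy-5-methyl-2-[2-(triethylsilyloxy)propan-2-yl]-4-(triisopropylsilyloxy)-2,3-dihydro-1-benzofuran-7-yl]-2-methylpropan-1-one
Product: 13 (2S,3aR)-3a-hydroxy-5-methyl-7-(2-methylpropanoyl)-2-[2-(triethylsilyloxy)propan-2-yl]-4-(triisopropylsilyloxy)-3,3a-dihydro-1-benzofuran-6(2H)-one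
Conditions: PhI(OAc)2 (1.1 equiv), MeCN–H2O (4:1), 0 °C
Reagents that add atoms: water O
Why: Oxidative dearomatisation of a phenol by a trivalent iodine reagent to a para-quinol, in which ligand exchange at O6 and loss of PhI make the ring electrophilic, water adds at C3a (para to O6) on the face of ring B opposite the bulky silyloxyisopropyl group on C2, which should set 3aR, and the O4 aryl silyl ether becomes a vinylogous silyl ester.

Step 8
Reactants: 13 (2S,3aR)-3a-hydroxy-5-methyl-7-(2-methylpropanoyl)-2-[2-(triethylsilyloxy)propan-2-yl]-4-(triisopropylsilyloxy)-3,3a-dihydro-1-benzofuran-6(2H)-one; 14 ethyl vinyl ether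
Product: 15 (2S,3aR)-3a-(1-ethoxy-2-iodoethoxy)-5-methyl-7-(2-methylpropanoyl)-2-[2-(triethylsilyloxy)propan-2-yl]-4-(triisopropylsilyloxy)-3,3a-dihydro-1-benzofuran-6(2H)-one (both epimers at the acetal carbon)
Conditions: NIS (1.5 equiv), 14 (5 equiv), CH2Cl2, −40 → 0 °C
Reagents that add atoms: N-iodosuccinimide O=C1CCC(=O)N1I
Why: Iodoacetalisation (alkoxy-iodination of a vinyl ether), in which the excess, far more nucleophilic vinyl ether takes up the iodonium ion before the deactivated C4=C5 enol ether can, and the resulting oxocarbenium ion is trapped by the C3a hydroxyl, the only free hydroxyl; the acetal epimers are of no consequence.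

Step 9
Reactants: 15 (2S,3aR)-3a-(1-ethoxy-2-iodoethoxy)-5-methyl-7-(2-methylpropanoyl)-2-[2-(triethylsilyloxy)propan-2-yl]-4-(triisopropylsilyloxy)-3,3a-dihydro-1-benzofuran-6(2H)-one
Product: 17 (2S,3aR,5S)-5-methyl-7-(2-methylpropanoyl)-2-[2-(triethylsilyloxy)propan-2-yl]-3,3a-dihydro-1-benzofuran-4,6(2H,5H)-dione bridged from C5 to O3a by CH2–CH(OEt) (acetal carbon as either epimer), via caesium enolate 16 (not isolated)
Conditions: CsF (3 equiv), DMF (0.01 M), 0 → 50 °C
Reagents that add atoms: none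
Why: Fluoride attacks silicon of the vinylogous silyl ester and releases the enolate delocalised over O4–C4–C5–C6–O6, whose central carbon C5 displaces iodide from the tethered CH2I in an intramolecular SN2 C-alkylation. The closest known reaction type is the intramolecular alpha-alkylation of cyclohexanone and cyclic 1,3-dione enolates that gives bicyclo[3.3.1]nonanones. The one new ring (C5, C1', acetal carbon, O, C3a, C4) closes 6-exo-tet at the CH2I carbon, enolexo for the C5=C6–O form of the enolate and enolendo for the O4–C4=C5 form, both allowed at this ring size, through a chair-like transition state with the C3a–O bond perpendicular to the enolate plane. C5 is the only stereocentre formed and the tether controls it: the two-atom link anchored on O3a can reach C5 only on the face that carries this oxygen, so C1' ends cis to O3a and the methyl group trans (5S). The step needs carbon rather than oxygen alkylation: O6 is out of reach, and closure through O4 is disfavoured because ring B holds C3 near the enolate plane, which forces the C3a–O bond axial, puts CH2I over the C5 lobe and turns it about 90° away from the in-plane lone pairs of O4, while the soft iodide also favours carbon. High dilution should suppress intermolecular alkylation, and the weakly basic dione enolate should leave the triethylsilyl ether, the acetal and the C7a vinylogous ester untouched.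

Step 10
Reactants: 17 the bridged ethyl acetal from step 9
Product: 18 (2S,3aR,5S)-2-(2-hydroxypropan-2-yl)-5-methyl-7-(2-methylpropanoyl)-3,3a-dihydro-1-benzofuran-4,6(2H,5H)-dione bridged from C5 to O3a by CH2–CH(OH) (lactol; either epimer)
Conditions: 1 M aq. HCl, THF, 0 °C → rt
Reagents that add atoms: water O
Why: Acid-catalysed hydrolysis of the cyclic acetal to the lactol with concurrent cleavage of the tertiary triethylsilyl ether, which touches no stereocentre of the target since the hemiacetal carbon is flattened in step 11.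

Step 11
Reactants: 18 the bridged lactol from step 10
Product: 20 (2S,3aR,5S)-3a-hydroxy-2-(2-hydroxypropan-2-yl)-5-methyl-5-(3-methylbut-2-en-1-yl)-7-(2-methylpropanoyl)-3,3a-dihydro-1-benzofuran-4,6(2H,5H)-dione, via open hydroxy aldehyde 19 (not isolated)
Conditions: i-PrPPh3I (5 equiv), n-BuLi (4.8 equiv), THF, 0 °C; then 18, −78 → 0 °C
Reagents that add atoms: isopropylidenetriphenylphosphorane CC(C)=P(c1ccccc1)(c1ccccc1)c1ccccc1
Why: Wittig olefination of a lactol through its ring-opened hydroxy aldehyde with a non-stabilised ylide, where excess ylide first takes up the two hydroxyl protons, the unhindered aldehyde should react far faster than the C4 ketone between two quaternary carbons or the two vinylogous-ester carbonyls, the new olefin has no geometry to control, and opening the bridge returns the free C3a hydroxyl.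

Compound list
1 | 2-methylbenzene-1,3,5-triol | Cc1c(O)cc(O)cc1O | starting material
2 | isobutyryl chloride (2-methylpropanoyl chloride) | CC(C)C(=O)Cl | starting material
3 | 2-methyl-1-(2,4,6-trihydroxy-3-methylphenyl)propan-1-one | CC(C)C(=O)c1c(O)cc(O)c(C)c1O | intermediate
4 | prenyl bromide (1-bromo-3-methylbut-2-ene) | CC(C)=CCBr | starting material
5 | 2-methyl-1-[2,4,6-trihydroxy-3-methyl-5-(3-methylbut-2-en-1-yl)phenyl]propan-1-one | Cc1c(O)c(C(=O)C(C)C)c(O)c(CC=C(C)C)c1O | intermediate
6 | 1-[2,6-dihydroxy-3-methyl-5-(3-methylbut-2-en-1-yl)-4-(triisopropylsilyloxy)phenyl]-2-methylpropan-1-one | Cc1c(O)c(C(=O)C(C)C)c(O)c(CC=C(C)C)c1O[Si](C(C)C)(C(C)C)C(C)C | intermediate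
7 | 4-methyl-6-(3-methylbut-2-en-1-yl)-2-(2-methylpropanoyl)-5-(triisopropylsilyloxy)-1,3-phenylene diacetate | Cc1c(OC(C)=O)c(C(=O)C(C)C)c(OC(C)=O)c(CC=C(C)C)c1O[Si](C(C)C)(C(C)C)C(C)C | intermediate
8 | 4-{[(2R)-3,3-dimethyloxiran-2-yl]methyl}-6-methyl-2-(2-methylpropanoyl)-5-(triisopropylsilyloxy)-1,3-phenylene diacetate | Cc1c(OC(C)=O)c(C(=O)C(C)C)c(OC(C)=O)c(C[C@H]2OC2(C)C)c1O[Si](C(C)C)(C(C)C)C(C)C | intermediate
9 | 1-[3-{[(2R)-3,3-dimethyloxiran-2-yl]methyl}-2,6-dihydroxy-5-methyl-4-(triisopropylsilyloxy)phenyl]-2-methylpropan-1-one | Cc1c(O)c(C(=O)C(C)C)c(O)c(C[C@H]2OC2(C)C)c1O[Si](C(C)C)(C(C)C)C(C)C | intermediate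
10 | 1-[(2S)-6-hydroxy-2-(2-hydroxypropan-2-yl)-5-methyl-4-(triisopropylsilyloxy)-2,3-dihydro-1-benzofuran-7-yl]-2-methylpropan-1-one | Cc1c(O)c(C(=O)C(C)C)c2O[C@H](C(C)(C)O)Cc2c1O[Si](C(C)C)(C(C)C)C(C)C | intermediate
11 | 2-methyl-1-[(2S)-5-methyl-6-(triethylsilyloxy)-2-[2-(triethylsilyloxy)propan-2-yl]-4-(triisopropylsilyloxy)-2,3-dihydro-1-benzofuran-7-yl]propan-1-one | Cc1c(O[Si](CC)(CC)CC)c(C(=O)C(C)C)c2O[C@H](C(C)(C)O[Si](CC)(CC)CC)Cc2c1O[Si](C(C)C)(C(C)C)C(C)C | intermediate
12 | 1-[(2S)-6-hydroxy-5-methyl-2-[2-(triethylsilyloxy)propan-2-yl]-4-(triisopropylsilyloxy)-2,3-dihydro-1-benzofuran-7-yl]-2-methylpropan-1-one | Cc1c(O)c(C(=O)C(C)C)c2O[C@H](C(C)(C)O[Si](CC)(CC)CC)Cc2c1O[Si](C(C)C)(C(C)C)C(C)C | intermediate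
13 | (2S,3aR)-3a-hydroxy-5-methyl-7-(2-methylpropanoyl)-2-[2-(triethylsilyloxy)propan-2-yl]-4-(triisopropylsilyloxy)-3,3a-dihydro-1-benzofuran-6(2H)-one | CC1C(=O)C(C(=O)C(C)C)=C2O[C@H](C(C)(C)O[Si](CC)(CC)CC)C[C@]2(O)C=1O[Si](C(C)C)(C(C)C)C(C)C | intermediate
14 | ethyl vinyl ether (ethoxyethene) | C=COCC | starting material
15 | (2S,3aR)-3a-(1-ethoxy-2-iodoethoxy)-5-methyl-7-(2-methylpropanoyl)-2-[2-(triethylsilyloxy)propan-2-yl]-4-(triisopropylsilyloxy)-3,3a-dihydro-1-benzofuran-6(2H)-one, acetal carbon as either epimer | CC1C(=O)C(C(=O)C(C)C)=C2O[C@H](C(C)(C)O[Si](CC)(CC)CC)C[C@]2(OC(CI)OCC)C=1O[Si](C(C)C)(C(C)C)C(C)C | intermediate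
16 | caesium C4/C6 enolate of 15 after loss of the triisopropylsilyl group (charge over O4–C4–C5–C6–O6) | CC1C(=O)C(C(=O)C(C)C)=C2O[C@H](C(C)(C)O[Si](CC)(CC)CC)C[C@]2(OC(CI)OCC)C=1[O-].[Cs+] | intermediate
17 | (2S,3aR,5S)-5-methyl-7-(2-methylpropanoyl)-2-[2-(triethylsilyloxy)propan-2-yl]-3,3a-dihydro-1-benzofuran-4,6(2H,5H)-dione with the bridge C5–CH2–CH(OEt)–O–C3a, acetal carbon as either epimer | CCOC3C[C@@]1(C)C(=O)C(C(=O)C(C)C)=C2O[C@H](C(C)(C)O[Si](CC)(CC)CC)C[C@]2(O3)C1=O | intermediate
18 | (2S,3aR,5S)-2-(2-hydroxypropan-2-yl)-5-methyl-7-(2-methylpropanoyl)-3,3a-dihydro-1-benzofuran-4,6(2H,5H)-dione with the lactol bridge C5–CH2–CH(OH)–O–C3a, either epimer | OC3C[C@@]1(C)C(=O)C(C(=O)C(C)C)=C2O[C@H](C(C)(C)O)C[C@]2(O3)C1=O | intermediate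
19 | 2-[(2S,3aR,5S)-3a-hydroxy-2-(2-hydroxypropan-2-yl)-5-methyl-7-(2-methylpropanoyl)-4,6-dioxo-2,3,3a,4,5,6-hexahydro-1-benzofuran-5-yl]acetaldehyde | O=CC[C@@]1(C)C(=O)C(C(=O)C(C)C)=C2O[C@H](C(C)(C)O)C[C@]2(O)C1=O | intermediate
20 | (2S,3aR,5S)-3a-hydroxy-2-(2-hydroxypropan-2-yl)-5-methyl-5-(3-methylbut-2-en-1-yl)-7-(2-methylpropanoyl)-3,3a-dihydro-1-benzofuran-4,6(2H,5H)-dione | CC(C)=CC[C@@]1(C)C(=O)C(C(=O)C(C)C)=C2O[C@H](C(C)(C)O)C[C@]2(O)C1=O | target

Total step count: 11. Longest linear sequence: 11 steps (1 to 20).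

Steps most likely to fail

Step 9. The enolate may close through O4 to a fused dioxene instead of through C5, or displacement at the acetal-flanked CH2I may be so slow that elimination or intermolecular alkylation takes over. Fallback: the two C5 substituents are introduced in the reverse order, so that the centre is set by an intermolecular methylation. An external electrophile should approach C5 from the face away from the axial C3a oxygen, which leaves the prenyl group cis to that oxygen without any tether. The fallback sets out from prenyl bromide 4 and commercial 2-methyl-1-(2,4,6-trihydroxyphenyl)propan-1-one F1 and returns to the route at the target 20. Double C-prenylation of F1 with 4 in aqueous KOH gives 2-methyl-1-[2,4,6-trihydroxy-3,5-bis(3-methylbut-2-en-1-yl)phenyl]propan-1-one F2. Silylation as in step 3 gives the para-O-triisopropylsilyl ether F3, and acetylation gives its diacetate F4. Shi epoxidation with one equivalent of oxidant converts one of the two equivalent prenyl groups into the (R)-epoxide F5. K2CO3 in MeOH frees the epoxy diphenol F6, which closes to the (2S)-dihydrobenzofuran carbinol F7 with the second prenyl group on C5. TESOTf gives the bis-triethylsilyl ether F8, and methanolysis leaves the carbinol triethylsilyl ether F9. PhI(OAc)2 in aqueous MeCN gives the (2S,3aR)-quinol F10. CsF and MeI in DMF should then give the (2S,3aR,5S) C-methylated silyl ether F11, and aqueous HCl in THF removes the triethylsilyl group to give 20.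

Step 7. Water may add at the ortho carbon C5 instead of C3a, acetate may be captured in its place, the new vinylogous silyl ester may hydrolyse, or the facial selectivity at C3a may be poor. Fallback: from phenol 12, the oxygen is brought in by a pericyclic rather than a cationic process. Dye-sensitised photo-oxygenation (O2, tetraphenylporphyrin, visible light, CH2Cl2–MeOH, −20 °C) adds singlet oxygen across C3a and C6 only, again from the face away from the C2 side chain. The adduct opens to the (2S,3aR)-3a-hydroperoxy dienone F12, which Me2S reduces to quinol 13, where the route is rejoined.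

Step 11. The hindered, strongly basic ylide may add to C7a of the vinylogous ester and open ring B, may enolise the aldehyde, or may induce cleavage of the non-enolisable 4,6-dione, all in place of olefination. Fallback: from lactol 18, the prenyl group is built in two non-basic operations. Aldehyde-selective methylenation (CH2I2, Zn, Ti(OiPr)4, THF) gives the (2S,3aR,5S)-5-allyl analogue of the target F13. Cross-metathesis of F13 with 2-methylbut-2-ene (second-generation Grubbs catalyst, CH2Cl2, 40 °C) gives the target 20.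

Further compounds
F1 | step 9 | 2-methyl-1-(2,4,6-trihydroxyphenyl)propan-1-one | CC(C)C(=O)c1c(O)cc(O)cc1O
F2 | step 9 | 2-methyl-1-[2,4,6-trihydroxy-3,5-bis(3-methylbut-2-en-1-yl)phenyl]propan-1-one | CC(C)C(=O)c1c(O)c(CC=C(C)C)c(O)c(CC=C(C)C)c1O
F3 | step 9 | 1-[2,6-dihydroxy-3,5-bis(3-methylbut-2-en-1-yl)-4-(triisopropylsilyloxy)phenyl]-2-methylpropan-1-one | CC(C)C(=O)c1c(O)c(CC=C(C)C)c(O[Si](C(C)C)(C(C)C)C(C)C)c(CC=C(C)C)c1O
F4 | step 9 | 4,6-bis(3-methylbut-2-en-1-yl)-2-(2-methylpropanoyl)-5-(triisopropylsilyloxy)-1,3-phenylene diacetate | CC(C)C(=O)c1c(OC(C)=O)c(CC=C(C)C)c(O[Si](C(C)C)(C(C)C)C(C)C)c(CC=C(C)C)c1OC(C)=O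
F5 | step 9 | 4-{[(2R)-3,3-dimethyloxiran-2-yl]methyl}-6-(3-methylbut-2-en-1-yl)-2-(2-methylpropanoyl)-5-(triisopropylsilyloxy)-1,3-phenylene diacetate | CC(C)C(=O)c1c(OC(C)=O)c(CC=C(C)C)c(O[Si](C(C)C)(C(C)C)C(C)C)c(C[C@H]2OC2(C)C)c1OC(C)=O
F6 | step 9 | 1-[3-{[(2R)-3,3-dimethyloxiran-2-yl]methyl}-2,6-dihydroxy-5-(3-methylbut-2-en-1-yl)-4-(triisopropylsilyloxy)phenyl]-2-methylpropan-1-one | CC(C)C(=O)c1c(O)c(CC=C(C)C)c(O[Si](C(C)C)(C(C)C)C(C)C)c(C[C@H]2OC2(C)C)c1O
F7 | step 9 | 1-[(2S)-6-hydroxy-2-(2-hydroxypropan-2-yl)-5-(3-methylbut-2-en-1-yl)-4-(triisopropylsilyloxy)-2,3-dihydro-1-benzofuran-7-yl]-2-methylpropan-1-one | CC(C)=CCc1c(O)c(C(=O)C(C)C)c2O[C@H](C(C)(C)O)Cc2c1O[Si](C(C)C)(C(C)C)C(C)C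
F8 | step 9 | 2-methyl-1-[(2S)-5-(3-methylbut-2-en-1-yl)-6-(triethylsilyloxy)-2-[2-(triethylsilyloxy)propan-2-yl]-4-(triisopropylsilyloxy)-2,3-dihydro-1-benzofuran-7-yl]propan-1-one | CC(C)=CCc1c(O[Si](CC)(CC)CC)c(C(=O)C(C)C)c2O[C@H](C(C)(C)O[Si](CC)(CC)CC)Cc2c1O[Si](C(C)C)(C(C)C)C(C)C
F9 | step 9 | 1-[(2S)-6-hydroxy-5-(3-methylbut-2-en-1-yl)-2-[2-(triethylsilyloxy)propan-2-yl]-4-(triisopropylsilyloxy)-2,3-dihydro-1-benzofuran-7-yl]-2-methylpropan-1-one | CC(C)=CCc1c(O)c(C(=O)C(C)C)c2O[C@H](C(C)(C)O[Si](CC)(CC)CC)Cc2c1O[Si](C(C)C)(C(C)C)C(C)C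
F10 | step 9 | (2S,3aR)-3a-hydroxy-5-(3-methylbut-2-en-1-yl)-7-(2-methylpropanoyl)-2-[2-(triethylsilyloxy)propan-2-yl]-4-(triisopropylsilyloxy)-3,3a-dihydro-1-benzofuran-6(2H)-one | CC(C)=CCC1C(=O)C(C(=O)C(C)C)=C2O[C@H](C(C)(C)O[Si](CC)(CC)CC)C[C@]2(O)C=1O[Si](C(C)C)(C(C)C)C(C)C
F11 | step 9 | (2S,3aR,5S)-3a-hydroxy-5-methyl-5-(3-methylbut-2-en-1-yl)-7-(2-methylpropanoyl)-2-[2-(triethylsilyloxy)propan-2-yl]-3,3a-dihydro-1-benzofuran-4,6(2H,5H)-dione | CC(C)=CC[C@@]1(C)C(=O)C(C(=O)C(C)C)=C2O[C@H](C(C)(C)O[Si](CC)(CC)CC)C[C@]2(O)C1=O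
F12 | step 7 | (2S,3aR)-3a-hydroperoxy-5-methyl-7-(2-methylpropanoyl)-2-[2-(triethylsilyloxy)propan-2-yl]-4-(triisopropylsilyloxy)-3,3a-dihydro-1-benzofuran-6(2H)-one | CC1C(=O)C(C(=O)C(C)C)=C2O[C@H](C(C)(C)O[Si](CC)(CC)CC)C[C@]2(OO)C=1O[Si](C(C)C)(C(C)C)C(C)C
F13 | step 11 | (2S,3aR,5S)-3a-hydroxy-2-(2-hydroxypropan-2-yl)-5-methyl-7-(2-methylpropanoyl)-5-(prop-2-en-1-yl)-3,3a-dihydro-1-benzofuran-4,6(2H,5H)-dione | C=CC[C@@]1(C)C(=O)C(C(=O)C(C)C)=C2O[C@H](C(C)(C)O)C[C@]2(O)C1=O
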